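Two questions stood over these flasks: how much complex with two exchanged each held at the end, and how that row ran.

common to all: starting complex 10 mM; time 6.0 min
- oak: incoming ligand 0.400 equiv
- alder: incoming ligand 1.00 equiv
- birch: incoming ligand 3.00 equiv
- larch: incoming ligand 10.0 equiv

    starting complex + incoming ligand ⇌ leaving ligand + complex with one exchanged (K1 = 68, k1 = 25 /M/min)
    complex with one exchanged + incoming ligand ⇌ leaving ligand + complex with two exchanged (K2 = 0.49, k2 = 24 /M/min)
    complex with two exchanged + incoming ligand ⇌ leaving ligand + complex with three exchanged (K3 = 80, k3 = 16 /M/min)
    leaving ligand + complex with two exchanged → side product A (k4 = 2.8 /M/min)
    complex with one exchanged → side product B (k5 = 0.063 /min)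

- [complex with two exchanged] at the end for oak, alder, birch, larch, in this order
- how the row runs (falls all the way / rises, then falls / falls, then rises / hardly changes / rises all the way)

- "hardly changes" means that all values lie within two and a half points (for a concentration: within two and a half percent of the largest)
- run time (oak): 6.0 min

I counted time constants. With incoming ligand held steady, each forward exchange is pseudo-first-order, and its time constant is one over the rate constant times the ligand concentration. Using 25 /M/min, I got 1.50. I called this, the run time over the time constant of step 1 at one equivalent of ligand, the lifetime count per equivalent. A flask's count is this number times its equivalents.

For a chain of equal forward steps with ligand held, the second product stands at the count squared over two, times exp of minus the count. That peaks at a count of two. Step 3 was slower than step 2, and ligand is used up, so both push the top towards more equivalents. With ligand held at its charge, a count of two came at 1.33 equivalents, my bound from below. With ligand held at its charge less the two equivalents that a full passage to complex with two exchanged takes, it came at 3.33 equivalents, my rough bound from above, with the steps still taken as equal. The back steps stayed outside this bracket.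

Oak's count was 0.600 and alder's was 1.50, so both stood below the bracket. Larch stood above it, with a count of 12.0 even on the lean reckoning. Birch lay inside it. So I expected a rise, then a fall.

The forecast gave 2.30%, 7.70%, 13.5% and 2.00% of the charge, and rises, then falls. It held that the complex “grows as the ligand dose rises to about 3 equiv”. That top lay inside my bracket, above the lower bound and below the upper one.

The simulation gave 2.35%, 7.50%, 13.9% and 1.75% of the charge, and rises, then falls, with the turn at 2.9 equiv.

Birch ended with 46% of its ligand, so its count on that ligand was 2.09, and birch held the highest value of the row. Larch ended with 72% of its ligand, a count of 10.8, and the forward chain at that count leaves 0.119%. Larch held more than that. Part of larch's residue came from step 2 running back together with the run stopping at 6.0 min: without that back step larch ended at 0.786%, and in a run of 60.0 min at 0.376%.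

The numbers belong to no real substance; what happens was integrated by code.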